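**Retrosynthetic overview**

1. Feature: ring A is a hydroquinone whose quinone form has C8a as the free CH next to alkylated C4a, while O2 on C3 can carry a one-carbon radical (C1) that reaches C8a through a six-membered transition state. Isochromanone numbering is used; the side chain is C1'–C5' outward from C3.
2. Target 17 ⇐ quinone lactone 16 (Zn/AcOH: quinone to hydroquinone, trichloroethyl ester to acid) ⇐ quinone oxalate half ester 15 by C1–C8a radical acylation. This closes the lactone (ring B), the only ring made; ring A is bought as a 1,4-dimethoxyarene and oxidised late.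
3. 15 ⇐ alcohol 12 (tert-butyl oxalate on O2, arene to quinone, tert-butyl off) ⇐ allylic alcohol 10 + pentenyl succinate 5 by C1'=C2' cross metathesis, then hydrogenation.
4. 10 ⇐ 2,5-dimethoxyphenylmagnesium bromide + (S)-epichlorohydrin (fixes C3); 5 ⇐ (S)-pent-4-en-2-ol (fixes C4') + succinic anhydride + 2,2,2-trichloroethanol.

Key step: step 10

Assumption: 2,5-dimethoxyphenylmagnesium bromide (THF solution) and tert-butyl chlorooxoacetate are taken as purchasable. From step 8 on, no amine base or HCl is used, because the C4 hydrogens of the alkylquinone are vinylogously acidic with a leaving group on C3, and HCl adds to quinones.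

**Route**

Step 1
Reactants: 1 succinic anhydride; 2 2,2,2-trichloroethanol
Product: 3 4-oxo-4-(2,2,2-trichloroethoxy)butanoic acid
Conditions: DMAP (0.1 equiv), toluene, 100 °C
Reagents that add atoms: none
Why: DMAP-catalysed alcoholysis of the cyclic anhydride opens it once and should stop at the half ester, because the carboxylic acid set free does not acylate the weakly nucleophilic alcohol.

Step 2
Reactants: 4 (S)-pent-4-en-2-ol; 3 4-oxo-4-(2,2,2-trichloroethoxy)butanoic acid
Product: 5 (2S)-pent-4-en-2-yl 2,2,2-trichloroethyl butanedioate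
Conditions: EDC hydrochloride (1.3 equiv), DMAP (0.1 equiv), CH2Cl2, 0 °C to rt
Reagents that add atoms: none
Why: Steglich esterification acylates the secondary alcohol on oxygen, so the (S) centre of 4, the future C4', is carried over unchanged.

Step 3
Reactants: 6 2,5-dimethoxyphenylmagnesium bromide; 7 (S)-epichlorohydrin
Product: 9 (2S)-2-[(2,5-dimethoxyphenyl)methyl]oxirane, via chlorohydrin 8 (not isolated)
Conditions: CuI (0.1 equiv), THF, −40 to −20 °C; then MeOH, 2 M aq. NaOH, 0 °C to rt
Reagents that add atoms: none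
Why: Copper-catalysed Grignard opening of the epoxide at its CH2 (SN2, much faster than displacement of chloride), then base-induced intramolecular Williamson closure onto CH2Cl, moves the epoxide across without breaking a bond at the stereocentre, so (S)-7 should give (S)-9, the future (R)-C3.

Step 4
Reactants: 9 (2S)-2-[(2,5-dimethoxyphenyl)methyl]oxirane
Product: 10 (2S)-1-(2,5-dimethoxyphenyl)but-3-en-2-ol
Conditions: trimethylsulfonium iodide (3 equiv), n-BuLi (2.9 equiv), THF, −10 °C to rt
Reagents that add atoms: trimethylsulfonium iodide, C[S+](C)C.[I-]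
Why: Epoxide-to-allylic-alcohol homologation with dimethylsulfonium methylide: the ylide opens the epoxide at CH2 and the sulfonium betaine eliminates dimethyl sulfide, adding one carbon as =CH2 with the C–O stereocentre untouched.

Step 5
Reactants: 10 (2S)-1-(2,5-dimethoxyphenyl)but-3-en-2-ol; 5 (2S)-pent-4-en-2-yl 2,2,2-trichloroethyl butanedioate
Product: 11 2,2,2-trichloroethyl (2S,4E,6S)-7-(2,5-dimethoxyphenyl)-6-hydroxyhept-4-en-2-yl butanedioate
Conditions: 5 (2.5 equiv), second-generation Hoveyda–Grubbs catalyst RuCl2(H2IMes)(=CH-C6H4-2-OiPr) (5 mol%), CH2Cl2, 40 °C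
Reagents that add atoms: none
Why: Olefin cross metathesis between a secondary allylic alcohol, which homodimerises slowly, and an unhindered terminal olefin in excess should join C1' to C2' with loss of ethene; neither stereocentre takes part and the alkene geometry does not matter because the double bond is hydrogenated next.

Step 6
Reactants: 11 2,2,2-trichloroethyl (2S,4E,6S)-7-(2,5-dimethoxyphenyl)-6-hydroxyhept-4-en-2-yl butanedioate
Product: 12 2,2,2-trichloroethyl (2S,6R)-7-(2,5-dimethoxyphenyl)-6-hydroxyheptan-2-yl butanedioate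
Conditions: H2 (1 atm), [Ir(cod)(PCy3)(py)]PF6 (2 mol%), CH2Cl2, rt
Reagents that add atoms: none
Why: Hydroxyl-directed homogeneous hydrogenation with the cationic iridium catalyst of Crabtree should saturate the disubstituted alkene while leaving the CCl3 group, the esters and the arene alone, where palladium on carbon would risk C–Cl hydrogenolysis; the descriptor at the carbinol changes from S to R only through the change in substituent priority.

Step 7
Reactants: 12 2,2,2-trichloroethyl (2S,6R)-7-(2,5-dimethoxyphenyl)-6-hydroxyheptan-2-yl butanedioate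
Product: 13 tert-butyl (2R,6S)-1-(2,5-dimethoxyphenyl)-6-{[4-oxo-4-(2,2,2-trichloroethoxy)butanoyl]oxy}heptan-2-yl oxalate
Conditions: tert-butyl chlorooxoacetate (1.5 equiv), pyridine (3 equiv), CH2Cl2, 0 °C
Reagents that add atoms: tert-butyl chlorooxoacetate, CC(C)(C)OC(=O)C(=O)Cl
Why: O-acylation of the secondary alcohol by the acid chloride installs the oxalate as its tert-butyl ester while the ring is still an arene, so the later quinone never meets HCl or an amine base; only the O–H bond reacts, so C3 keeps its configuration.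

Step 8
Reactants: 13 tert-butyl (2R,6S)-1-(2,5-dimethoxyphenyl)-6-{[4-oxo-4-(2,2,2-trichloroethoxy)butanoyl]oxy}heptan-2-yl oxalate
Product: 14 tert-butyl (2R,6S)-1-(3,6-dioxocyclohexa-1,4-dien-1-yl)-6-{[4-oxo-4-(2,2,2-trichloroethoxy)butanoyl]oxy}heptan-2-yl oxalate
Conditions: (NH4)2Ce(NO3)6 (2.5 equiv), MeCN/H2O (2:1), 0 °C, 15 min
Reagents that add atoms: water, O
Why: Oxidative demethylation of the 1,4-dimethoxyarene by tetravalent cerium through the arene radical cation, with water delivering the quinone oxygens, should leave the esters, the CCl3 group and the tert-butyl oxalate untouched under short, cold, acidic conditions.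

Step 9
Reactants: 14 tert-butyl (2R,6S)-1-(3,6-dioxocyclohexa-1,4-dien-1-yl)-6-{[4-oxo-4-(2,2,2-trichloroethoxy)butanoyl]oxy}heptan-2-yl oxalate
Product: 15 2-{[(2R,6S)-1-(3,6-dioxocyclohexa-1,4-dien-1-yl)-6-{[4-oxo-4-(2,2,2-trichloroethoxy)butanoyl]oxy}heptan-2-yl]oxy}-2-oxoacetic acid
Conditions: TFA/CH2Cl2 (1:4), 0 °C to rt; evaporation from toluene
Reagents that add atoms: none
Why: Acidolysis of the tert-butyl ester (loss of 2-methylpropene through the tert-butyl cation) should free the oxalic half acid without water or base, which the secondary alkyl oxalate and the quinone would not tolerate.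

Step 10
Reactants: 15 2-{[(2R,6S)-1-(3,6-dioxocyclohexa-1,4-dien-1-yl)-6-{[4-oxo-4-(2,2,2-trichloroethoxy)butanoyl]oxy}heptan-2-yl]oxy}-2-oxoacetic acid
Product: 16 2,2,2-trichloroethyl (2S)-5-[(3R)-1,5,8-trioxo-3,4,5,8-tetrahydro-1H-isochromen-3-yl]pentan-2-yl butanedioate
Conditions: AgNO3 (0.3 equiv), (NH4)2S2O8 (2 equiv, added over 2 h), MeCN/H2O (3:1), 0.005 M, 35 °C, Ar
Reagents that add atoms: none
Why: Proposed new method: persulfate oxidises monovalent silver to divalent silver, which takes one electron from the oxalate carboxylate of 15; loss of CO2 leaves the alkoxycarbonyl radical on O2, whose carbon C1 adds to the unsubstituted quinone carbon C8a, and the resulting C4a radical (tertiary, next to the C5 carbonyl) is oxidised with loss of the C8a proton to return the quinone, now fused to the lactone. The closest known reactions are the AgNO3 and persulfate decarboxylative radical alkylation of quinones (Jacobsen–Torssell type), Minisci alkoxycarbonylation of heteroarenes with oxalic acid monoesters and acyl radical additions to quinones; new here is an alkoxycarbonyl radical as the partner and its use to close a lactone. The lactone ring closes in the 6-endo-trig mode on the C4a=C8a double bond. No stereocentre is made, and C3 and C4' keep their configuration because no bond to either is broken. The step needs 6-endo attack at C8a to beat 5-exo ipso attack at C4a, loss of a second CO2 (which would give a C3 alkyl radical) and intermolecular addition: nucleophilic radicals prefer the free CH of an alkylquinone, the spiro radical from ipso attack cannot be oxidised back to a quinone and can only revert or shift its acyl group to the same C4a radical, a secondary alkoxycarbonyl radical fragments slowly at 35 °C, and high dilution with slow oxidant addition holds back bimolecular paths. The neutral product should be extracted at once and carried on without storage, because acylquinones are strong electrophiles.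

Step 11
Reactants: 16 2,2,2-trichloroethyl (2S)-5-[(3R)-1,5,8-trioxo-3,4,5,8-tetrahydro-1H-isochromen-3-yl]pentan-2-yl butanedioate
Product: 17 4-oxo-4-{[(2S)-5-[(3R)-5,8-dihydroxy-1-oxo-3,4-dihydro-1H-isochromen-3-yl]pentan-2-yl]oxy}butanoic acid (aspergimarin B)
Conditions: Zn dust (15 equiv), AcOH/THF (1:1), rt, Ar
Reagents that add atoms: none
Why: Zinc in acetic acid should reduce the quinone to the hydroquinone and, by two-electron reduction of the CCl3 group with β-elimination of the carboxylate, cleave the trichloroethyl ester; the alkyl esters, the lactone and both stereocentres are not affected.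

**Compound list**

1 | succinic anhydride | O=C1CCC(=O)O1 | starting material
2 | 2,2,2-trichloroethanol | OCC(Cl)(Cl)Cl | starting material
3 | 4-oxo-4-(2,2,2-trichloroethoxy)butanoic acid | O=C(O)CCC(=O)OCC(Cl)(Cl)Cl | intermediate
4 | (S)-pent-4-en-2-ol | C[C@@H](CC=C)O | starting material
5 | (2S)-pent-4-en-2-yl 2,2,2-trichloroethyl butanedioate | C[C@@H](CC=C)OC(=O)CCC(=O)OCC(Cl)(Cl)Cl | intermediate
6 | 2,5-dimethoxyphenylmagnesium bromide | COc1ccc(OC)c([Mg]Br)c1 | starting material
7 | (S)-epichlorohydrin, (2S)-2-(chloromethyl)oxirane | ClC[C@@H]1CO1 | starting material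
8 | (2S)-1-chloro-3-(2,5-dimethoxyphenyl)propan-2-ol | ClC[C@@H](O)Cc1cc(OC)ccc1OC | intermediate (not isolated)
9 | (2S)-2-[(2,5-dimethoxyphenyl)methyl]oxirane | C1[C@@H](O1)Cc2cc(OC)ccc2OC | intermediate
10 | (2S)-1-(2,5-dimethoxyphenyl)but-3-en-2-ol | C=C[C@@H](O)Cc1cc(OC)ccc1OC | intermediate
11 | 2,2,2-trichloroethyl (2S,4E,6S)-7-(2,5-dimethoxyphenyl)-6-hydroxyhept-4-en-2-yl butanedioate | C[C@@H](C/C=C/[C@@H](O)Cc1cc(OC)ccc1OC)OC(=O)CCC(=O)OCC(Cl)(Cl)Cl | intermediate
12 | 2,2,2-trichloroethyl (2S,6R)-7-(2,5-dimethoxyphenyl)-6-hydroxyheptan-2-yl butanedioate | C[C@@H](CCC[C@@H](O)Cc1cc(OC)ccc1OC)OC(=O)CCC(=O)OCC(Cl)(Cl)Cl | intermediate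
13 | tert-butyl (2R,6S)-1-(2,5-dimethoxyphenyl)-6-{[4-oxo-4-(2,2,2-trichloroethoxy)butanoyl]oxy}heptan-2-yl oxalate | C[C@@H](CCC[C@@H](OC(=O)C(=O)OC(C)(C)C)Cc1cc(OC)ccc1OC)OC(=O)CCC(=O)OCC(Cl)(Cl)Cl | intermediate
14 | tert-butyl (2R,6S)-1-(3,6-dioxocyclohexa-1,4-dien-1-yl)-6-{[4-oxo-4-(2,2,2-trichloroethoxy)butanoyl]oxy}heptan-2-yl oxalate | C[C@@H](CCC[C@@H](OC(=O)C(=O)OC(C)(C)C)CC1=CC(=O)C=CC1=O)OC(=O)CCC(=O)OCC(Cl)(Cl)Cl | intermediate
15 | 2-{[(2R,6S)-1-(3,6-dioxocyclohexa-1,4-dien-1-yl)-6-{[4-oxo-4-(2,2,2-trichloroethoxy)butanoyl]oxy}heptan-2-yl]oxy}-2-oxoacetic acid | C[C@@H](CCC[C@@H](OC(=O)C(=O)O)CC1=CC(=O)C=CC1=O)OC(=O)CCC(=O)OCC(Cl)(Cl)Cl | intermediate (key-step precursor)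
16 | 2,2,2-trichloroethyl (2S)-5-[(3R)-1,5,8-trioxo-3,4,5,8-tetrahydro-1H-isochromen-3-yl]pentan-2-yl butanedioate | C[C@@H](CCC[C@@H]1CC2=C(C(=O)C=CC2=O)C(=O)O1)OC(=O)CCC(=O)OCC(Cl)(Cl)Cl | intermediate (key-step product)
17 | aspergimarin B, 4-oxo-4-{[(2S)-5-[(3R)-5,8-dihydroxy-1-oxo-3,4-dihydro-1H-isochromen-3-yl]pentan-2-yl]oxy}butanoic acid | C[C@@H](CCC[C@@H]1Cc2c(O)ccc(O)c2C(=O)O1)OC(=O)CCC(=O)O | target

**Step count and risk**

Total step count: 11. Longest linear sequence: 9 steps (steps 3 to 11 from 7; the branch through steps 1 and 2 is equally long).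

Steps most likely to fail:

Step 10 (key step). The alkoxycarbonyl radical may lose CO2 before it closes, may attack C4a in the 5-exo mode, or the product quinone may be attacked further by radicals or water. The fallback uses known chemistry, sets out from 12 and comes back at 16. Oxa-Pictet–Spengler cyclisation of 12 with dimethoxymethane and BF3·OEt2 in CH2Cl2 should close the pyran ring at the only free position ortho to the tether, giving 2,2,2-trichloroethyl (2S)-5-[(3R)-5,8-dimethoxy-3,4-dihydro-1H-isochromen-3-yl]pentan-2-yl butanedioate F1. Oxidation of its C1 benzylic ether methylene with pyridinium chlorochromate (C5H5NH)[CrO3Cl] in refluxing CH2Cl2 should give 2,2,2-trichloroethyl (2S)-5-[(3R)-5,8-dimethoxy-1-oxo-3,4-dihydro-1H-isochromen-3-yl]pentan-2-yl butanedioate F2. Oxidative demethylation of F2 with AgO and HNO3 in dioxane should then give 16.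

Step 5. The cross coupling may stall through redox isomerisation of the allylic alcohol to a ketone by ruthenium hydride species, or through homodimerisation outrunning the cross reaction. The fallback replaces metathesis by an acetylide opening of the epoxide; it sets out from 9 and comes back at 13.
- (S)-But-3-yn-2-ol is silylated (TBSCl, imidazole, DMF) to tert-butyl[(2S)-but-3-yn-2-yloxy]dimethylsilane F3.
- Its lithium acetylide (n-BuLi, then BF3·OEt2, THF, −78 °C) should open 9 at the CH2 to give (2R,6S)-6-[(tert-butyldimethylsilyl)oxy]-1-(2,5-dimethoxyphenyl)hept-4-yn-2-ol F4.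
- Hydrogenation (H2, Pd/C, EtOAc) should give (2R,6S)-6-[(tert-butyldimethylsilyl)oxy]-1-(2,5-dimethoxyphenyl)heptan-2-ol F5.
- Acylation with tert-butyl chlorooxoacetate and pyridine should give tert-butyl (2R,6S)-6-[(tert-butyldimethylsilyl)oxy]-1-(2,5-dimethoxyphenyl)heptan-2-yl oxalate F6.
- HF·pyridine in THF should remove the silyl group to give tert-butyl (2R,6S)-1-(2,5-dimethoxyphenyl)-6-hydroxyheptan-2-yl oxalate F7.
- Esterification of F7 with acid 3 (EDC hydrochloride, DMAP) gives 13.

Step 11. The electrophilic acylquinone may decompose while it is handled, and the CCl3 group may be reduced only in part while the hydroquinone re-oxidises in air. The fallback separates the two reductions; it sets out from 16 and comes back at 17. The extract of step 10 is shaken at once with aqueous Na2S2O4 in EtOAc to give the stable, purifiable 2,2,2-trichloroethyl (2S)-5-[(3R)-5,8-dihydroxy-1-oxo-3,4-dihydro-1H-isochromen-3-yl]pentan-2-yl butanedioate F8. The trichloroethyl ester of F8 is then cleaved with Zn dust in THF/1 M aq. KH2PO4 under argon to give 17.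

**Further compounds**

F1 | step 10 | 2,2,2-trichloroethyl (2S)-5-[(3R)-5,8-dimethoxy-3,4-dihydro-1H-isochromen-3-yl]pentan-2-yl butanedioate | C[C@@H](CCC[C@@H]1Cc2c(OC)ccc(OC)c2CO1)OC(=O)CCC(=O)OCC(Cl)(Cl)Cl
F2 | step 10 | 2,2,2-trichloroethyl (2S)-5-[(3R)-5,8-dimethoxy-1-oxo-3,4-dihydro-1H-isochromen-3-yl]pentan-2-yl butanedioate | C[C@@H](CCC[C@@H]1Cc2c(OC)ccc(OC)c2C(=O)O1)OC(=O)CCC(=O)OCC(Cl)(Cl)Cl
F3 | step 5 | tert-butyl[(2S)-but-3-yn-2-yloxy]dimethylsilane | C[C@@H](C#C)O[Si](C)(C)C(C)(C)C
F4 | step 5 | (2R,6S)-6-[(tert-butyldimethylsilyl)oxy]-1-(2,5-dimethoxyphenyl)hept-4-yn-2-ol | C[C@@H](C#CC[C@@H](O)Cc1cc(OC)ccc1OC)O[Si](C)(C)C(C)(C)C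
F5 | step 5 | (2R,6S)-6-[(tert-butyldimethylsilyl)oxy]-1-(2,5-dimethoxyphenyl)heptan-2-ol | C[C@@H](CCC[C@@H](O)Cc1cc(OC)ccc1OC)O[Si](C)(C)C(C)(C)C
F6 | step 5 | tert-butyl (2R,6S)-6-[(tert-butyldimethylsilyl)oxy]-1-(2,5-dimethoxyphenyl)heptan-2-yl oxalate | C[C@@H](CCC[C@@H](OC(=O)C(=O)OC(C)(C)C)Cc1cc(OC)ccc1OC)O[Si](C)(C)C(C)(C)C
F7 | step 5 | tert-butyl (2R,6S)-1-(2,5-dimethoxyphenyl)-6-hydroxyheptan-2-yl oxalate | C[C@H](O)CCC[C@@H](OC(=O)C(=O)OC(C)(C)C)Cc1cc(OC)ccc1OC
F8 | step 11 | 2,2,2-trichloroethyl (2S)-5-[(3R)-5,8-dihydroxy-1-oxo-3,4-dihydro-1H-isochromen-3-yl]pentan-2-yl butanedioate | C[C@@H](CCC[C@@H]1Cc2c(O)ccc(O)c2C(=O)O1)OC(=O)CCC(=O)OCC(Cl)(Cl)Cl
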